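**Retrosynthetic overview**

1. (M)-Bisoflavolin D comes from BBr3 demethylation of the (M) atropisomer of its hexamethyl ether, which is separated from the racemate on a chiral phase. The axis is sorted, not set.
2. Feature: unit 1 is the genistein joined through C3' of its ring B, unit 2 the one joined through C8. Ring A of unit 1 has O1 on C8a and the carbonyl carbon C4 on the neighbouring C4a, with the C5 oxygen next to C4a. This is the pattern left when a 3-alkoxybenzyne takes oxygen at its far carbon and an acyl carbon at its near carbon.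
3. Key disconnection: O1–C8a, C4–C4a and O1–C2 of unit 1 lead back to 3,5-dimethoxybenzyne (from its 2-silylaryl triflate) and an (E)-3-methoxy-2-arylacrylic acid that already carries permethylated unit 2.
4. The acid comes from its tert-butyl ester, made by Suzuki–Miyaura coupling (C3'–C8) of 8-iodo-tri-O-methylgenistein with an aryl boronate that already bears the 3-methoxyacrylate. The base-labile pyranone of unit 2 therefore never meets Claisen or saponification conditions.
5. Ring order: all rings of unit 2 come intact from genistein, ring B of unit 1 from 3-bromo-4-methoxyphenylacetic acid, ring A of unit 1 arrives as the aryne, and ring C of unit 1 closes last in the same flask.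

Key step: step 11

Assumption: the C3'–C8 axis is taken as configurationally stable at and below room temperature, as the (M) descriptor of the natural product implies, and as freely rotating at 125 °C. SMILES cannot show the axis, so atropisomers share one string and the descriptor is carried in the name. The descriptor is the same for the hexamethyl ether and the hexaphenol, because C4' (ring B) and C8a (unit 2) rank first at the two ends in both.

Notation: Ar = 3-[5,7-dimethoxy-3-(4-methoxyphenyl)-4-oxo-4H-chromen-8-yl]-4-methoxyphenyl.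

**Route**

Step 1
Reactants: 1 genistein
Product: 2 5,7-dimethoxy-3-(4-methoxyphenyl)-4H-chromen-4-one (tri-O-methylgenistein)
Conditions: Me2SO4 (excess), K2CO3, acetone, reflux
Reagents that add atoms: dimethyl sulfate COS(=O)(=O)OC
Why: Williamson O-methylation of the three phenoxides, in which the hydrogen-bonded C5 hydroxyl reacts last and is the reason for the excess reagent and the prolonged reflux.

Step 2
Reactants: 2 tri-O-methylgenistein
Product: 3 8-iodo-5,7-dimethoxy-3-(4-methoxyphenyl)-4H-chromen-4-one
Conditions: I2 (1.05 equiv), CF3CO2Ag, CH2Cl2, 0 → 20 °C, dark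
Reagents that add atoms: iodine II
Why: Electrophilic aromatic iodination with silver-activated iodine, which with the C5 oxygen methylated should go to C8 of ring A (one flanking methoxy group) and not to C6 (between two methoxy groups), ring A being far more electron-rich than the anisole ring B.

Step 3
Reactants: 4 2-(3-bromo-4-methoxyphenyl)acetic acid
Product: 5 tert-butyl 2-(3-bromo-4-methoxyphenyl)acetate
Conditions: Cl3CC(=NH)Ot-Bu, BF3·OEt2 (cat.), CH2Cl2/cyclohexane, 20 °C
Reagents that add atoms: tert-butyl 2,2,2-trichloroacetimidate CC(C)(C)OC(=N)C(Cl)(Cl)Cl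
Why: Acid-catalysed imidate esterification (transfer of a tert-butyl cation to the carboxylic acid) installs an ester that can later be removed by acid without any hydroxide.

Step 4
Reactants: 5 tert-butyl 2-(3-bromo-4-methoxyphenyl)acetate
Product: 7 tert-butyl (E)-2-(3-bromo-4-methoxyphenyl)-3-methoxyacrylate, via sodium formyl enolate 6 (not isolated)
Conditions: NaH, HCO2Me, THF, 0 → 20 °C; then Me2SO4, DMF, 0 → 20 °C
Reagents that add atoms: methyl formate COC=O; dimethyl sulfate COS(=O)(=O)OC
Why: Crossed Claisen formylation of the ester enolate gives the stabilised enolate 6, which the hard electrophile dimethyl sulfate should alkylate on oxygen to the push–pull enol ether, expected mainly as the (E) isomer; a (Z) contaminant would be harmless because ring closure in step 11 erases the alkene geometry.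

Step 5
Reactants: 7 tert-butyl (E)-2-(3-bromo-4-methoxyphenyl)-3-methoxyacrylate
Product: 8 tert-butyl (E)-3-methoxy-2-[4-methoxy-3-(4,4,5,5-tetramethyl-1,3,2-dioxaborolan-2-yl)phenyl]acrylate
Conditions: B2pin2, PdCl2(dppf) (5 mol %), KOAc, 1,4-dioxane, 90 °C
Reagents that add atoms: bis(pinacolato)diboron CC1(C)OB(OC1(C)C)B1OC(C)(C)C(C)(C)O1
Why: Miyaura borylation of the aryl bromide under weakly basic acetate conditions, which the tert-butyl ester and the enol ether tolerate.

Step 6
Reactants: 3 8-iodo-5,7-dimethoxy-3-(4-methoxyphenyl)-4H-chromen-4-one; 8 aryl pinacol boronate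
Product: 9 tert-butyl (E)-3-methoxy-2-Ar-acrylate (racemic axis)
Conditions: Pd(OAc)2 (5 mol %), SPhos (10 mol %), K3PO4, toluene/H2O 10:1, 80 °C
Reagents that add atoms: none
Why: Suzuki–Miyaura coupling in which the bulky, electron-rich SPhos ligand should let zerovalent palladium insert into the doubly ortho-substituted C8–I bond and release the tri-ortho-substituted biaryl, while the biphasic phosphate medium is mild enough for the pyranone, the enol ether and the ester; the new axis forms racemic.

Step 7
Reactants: 9 tert-butyl (E)-3-methoxy-2-Ar-acrylate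
Product: 10 (E)-3-methoxy-2-Ar-acrylic acid (racemic axis)
Conditions: CF3CO2H/CH2Cl2 1:4, anhydrous, 0 → 20 °C
Reagents that add atoms: none
Why: Acidolysis of the tert-butyl ester (alkyl–oxygen cleavage with loss of 2-methylpropene) under anhydrous conditions spares the aryl methyl ethers, the pyranone and the push–pull enol ether, whereas the hydroxide needed to saponify a methyl 3-methoxyacrylate would open the pyranone of unit 2.

Step 8
Reactants: 11 3,5-dimethoxyphenol
Product: 12 3,5-dimethoxyphenyl N-isopropylcarbamate
Conditions: i-PrNCO, Et3N (cat.), CH2Cl2, 20 °C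
Reagents that add atoms: isopropyl isocyanate CC(C)N=C=O
Why: Base-catalysed addition of the phenol to the isocyanate gives an N-monosubstituted carbamate that serves first as ortho director and later as a base-labile protecting group.

Step 9
Reactants: 12 3,5-dimethoxyphenyl N-isopropylcarbamate
Product: 16 3,5-dimethoxy-2-(trimethylsilyl)phenyl N-isopropylcarbamate, via N-silyl carbamate 13 (not isolated), via aryllithium 14 (not isolated), via bis-silyl carbamate 15 (not isolated)
Conditions: TMSOTf, TMEDA, Et2O, 0 → 20 °C; n-BuLi, TMEDA, −78 °C; TMSCl, −78 → 20 °C; aq. NaHSO4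
Reagents that add atoms: chlorotrimethylsilane C[Si](C)(C)Cl
Why: Directed ortho-metalation in which the carbamate, N-silylated in the flask so that no N–H consumes base, should steer n-BuLi to C2 (also flanked by the C3 methoxy group) and not to C4 between the two weaker methoxy directors, the aryllithium being silylated at −78 °C before an anionic Fries shift can start and the N–Si bond being hydrolysed on work-up.

Step 10
Reactants: 16 3,5-dimethoxy-2-(trimethylsilyl)phenyl N-isopropylcarbamate
Product: 18 3,5-dimethoxy-2-(trimethylsilyl)phenyl trifluoromethanesulfonate, via silylphenol 17 (not isolated)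
Conditions: DBU, Et2NH, MeCN, 40 °C; then PhNTf2, 20 °C
Reagents that add atoms: N-phenylbis(trifluoromethanesulfonimide) O=S(=O)(N(c1ccccc1)S(=O)(=O)C(F)(F)F)C(F)(F)F
Why: E1cB cleavage of the carbamate (DBU removes N–H, the phenoxide leaves and Et2NH traps the isocyanate as a urea) followed by O-sulfonylation of the phenoxide in the same flask, which avoids isolating the electron-rich, protodesilylation-prone silylphenol 17.

Step 11
Reactants: 10 (E)-3-methoxy-2-Ar-acrylic acid; 18 3,5-dimethoxy-2-(trimethylsilyl)phenyl trifluoromethanesulfonate (2 equiv)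
Product: 23 racemic hexa-O-methylbisoflavolin D, via benzyne 19 (not isolated), via aryl carbanion 20 (not isolated), via benzoxetene alkoxide 21 (not isolated), via acyl phenoxide 22 (not isolated)
Conditions: CsF (5 equiv, dried), THF (dilute), sealed tube, 125 °C
Reagents that add atoms: none
Why: Proposed new method: fluoride removes the silyl group of 18 and triflate leaves to give aryne 19, whose carbon remote from the flanking methoxy group takes up the cesium carboxylate of 10, because the negative charge then develops on the carbon next to the inductively withdrawing methoxy group (carbanion 20). The carbanion adds to its own ester carbonyl (four-membered alkoxide 21) and ring opening gives the ortho-acyl phenoxide 22, an anionic 1,3 O-to-C acyl shift that forms O1–C8a and C4–C4a. Phenoxide 22 then closes ring C by 6-endo-trig conjugate addition to the 3-methoxy enone and E1cB loss of methoxide (O1–C2), which also erases the alkene geometry. The closest known reaction type is the CsF-mediated insertion of arynes into the C–O bond of carboxylic acids in hot THF, which delivers ortho-hydroxyaryl ketones, 4-chromanones from acrylic acids and flavones from arylpropiolic acids; a 3-methoxyacrylic acid leading to an isoflavone is the untested extension, and the ring closure itself mirrors the cyclisation of 2-hydroxyaryl enaminones to chromones. The step needs regioselective capture of the aryne, secured by the methoxy group beside the triple bond of 19, and attack of the carbanion on the carbonyl carbon in preference to protonation (plain aryl ester) or conjugate attack on the methoxy-bearing carbon (isomeric 3-arylcoumarin), which hot, dilute, aprotic THF and the s-trans ester conformation should favour. No stereocentre is formed, and the biaryl axis stays racemic at this temperature.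

Step 12
Reactants: 23 racemic hexa-O-methylbisoflavolin D
Product: 24 (M)-hexa-O-methylbisoflavolin D
Conditions: preparative HPLC, amylose tris(3,5-dimethylphenylcarbamate) phase, n-hexane/i-PrOH, 20 °C
Reagents that add atoms: none
Why: Chromatographic resolution on a polysaccharide chiral stationary phase, in which no bond is formed and the only stereogenic element (the C3'–C8 axis) is sorted, the (M) fraction to be assigned by comparing its electronic circular dichroism curve with the computed one and, after step 13, with that of the natural product.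

Step 13
Reactants: 24 (M)-hexa-O-methylbisoflavolin D
Product: 25 (M)-bisoflavolin D
Conditions: BBr3 (excess), CH2Cl2, −78 → 20 °C; then MeOH, H2O, 0 °C
Reagents that add atoms: none
Why: Lewis acid ether cleavage (bromide attacks the methyl group of each BBr3-complexed aryl methyl ether in an SN2 step) touches no bond at the axis, so holding the mixture at or below 20 °C should carry the (M) configuration of 24 into 25.

**Compound list**

1 | genistein, 5,7-dihydroxy-3-(4-hydroxyphenyl)-4H-chromen-4-one | O=c1c(-c2ccc(O)cc2)coc2cc(O)cc(O)c12 | starting material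
2 | 5,7-dimethoxy-3-(4-methoxyphenyl)-4H-chromen-4-one | O=c1c(-c2ccc(OC)cc2)coc2cc(OC)cc(OC)c12 | intermediate
3 | 8-iodo-5,7-dimethoxy-3-(4-methoxyphenyl)-4H-chromen-4-one | O=c1c(-c2ccc(OC)cc2)coc2c(I)c(OC)cc(OC)c12 | intermediate
4 | 2-(3-bromo-4-methoxyphenyl)acetic acid | COc1ccc(CC(=O)O)cc1Br | starting material
5 | tert-butyl 2-(3-bromo-4-methoxyphenyl)acetate | COc1ccc(CC(=O)OC(C)(C)C)cc1Br | intermediate
6 | sodium enolate of tert-butyl 2-(3-bromo-4-methoxyphenyl)-3-oxopropanoate | [Na+].[O-]C=C(C(=O)OC(C)(C)C)c1ccc(OC)c(Br)c1 | intermediate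
7 | tert-butyl (E)-2-(3-bromo-4-methoxyphenyl)-3-methoxyacrylate | CO/C=C(/C(=O)OC(C)(C)C)c1ccc(OC)c(Br)c1 | intermediate
8 | tert-butyl (E)-3-methoxy-2-[4-methoxy-3-(4,4,5,5-tetramethyl-1,3,2-dioxaborolan-2-yl)phenyl]acrylate | CO/C=C(/C(=O)OC(C)(C)C)c1ccc(OC)c(B2OC(C)(C)C(C)(C)O2)c1 | intermediate
9 | tert-butyl (E)-2-{3-[5,7-dimethoxy-3-(4-methoxyphenyl)-4-oxo-4H-chromen-8-yl]-4-methoxyphenyl}-3-methoxyacrylate, racemic axis | CO/C=C(/C(=O)OC(C)(C)C)c1ccc(OC)c(-c2c(OC)cc(OC)c3c(=O)c(-c4ccc(OC)cc4)coc23)c1 | intermediate
10 | (E)-2-{3-[5,7-dimethoxy-3-(4-methoxyphenyl)-4-oxo-4H-chromen-8-yl]-4-methoxyphenyl}-3-methoxyacrylic acid, racemic axis | CO/C=C(/C(=O)O)c1ccc(OC)c(-c2c(OC)cc(OC)c3c(=O)c(-c4ccc(OC)cc4)coc23)c1 | intermediate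
11 | 3,5-dimethoxyphenol | COc1cc(O)cc(OC)c1 | starting material
12 | 3,5-dimethoxyphenyl N-isopropylcarbamate | COc1cc(OC)cc(OC(=O)NC(C)C)c1 | intermediate
13 | 3,5-dimethoxyphenyl N-isopropyl-N-(trimethylsilyl)carbamate | COc1cc(OC)cc(OC(=O)N(C(C)C)[Si](C)(C)C)c1 | intermediate
14 | 2-lithio-3,5-dimethoxyphenyl N-isopropyl-N-(trimethylsilyl)carbamate | COc1cc(OC)c([Li])c(OC(=O)N(C(C)C)[Si](C)(C)C)c1 | intermediate
15 | 3,5-dimethoxy-2-(trimethylsilyl)phenyl N-isopropyl-N-(trimethylsilyl)carbamate | COc1cc(OC)c([Si](C)(C)C)c(OC(=O)N(C(C)C)[Si](C)(C)C)c1 | intermediate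
16 | 3,5-dimethoxy-2-(trimethylsilyl)phenyl N-isopropylcarbamate | COc1cc(OC)c([Si](C)(C)C)c(OC(=O)NC(C)C)c1 | intermediate
17 | 3,5-dimethoxy-2-(trimethylsilyl)phenol (present as its DBU-H phenoxide) | COc1cc(OC)c([Si](C)(C)C)c(O)c1 | intermediate
18 | 3,5-dimethoxy-2-(trimethylsilyl)phenyl trifluoromethanesulfonate | COc1cc(OC)c([Si](C)(C)C)c(OS(=O)(=O)C(F)(F)F)c1 | intermediate
19 | 3,5-dimethoxybenzyne (1,2-didehydro-3,5-dimethoxybenzene) | COC1=CC(OC)=CC#C1 | intermediate
20 | cesium salt of the 3,5-dimethoxyphenyl ester of acid 10, carbanion on the ring carbon between the ester-oxygen carbon and a methoxy carbon | [Cs+].CO/C=C(/C(=O)Oc1cc(OC)cc(OC)[c-]1)c1ccc(OC)c(-c2c(OC)cc(OC)c3c(=O)c(-c4ccc(OC)cc4)coc23)c1 | intermediate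
21 | cesium alkoxide of the four-membered 2H-benzoxete formed when the carbanion of 20 adds to its ester carbonyl (dimethoxy benzo ring, (E)-2-methoxy-1-Ar-vinyl group on the alkoxide carbon) | [Cs+].CO/C=C(/C1([O-])Oc2cc(OC)cc(OC)c12)c1ccc(OC)c(-c2c(OC)cc(OC)c3c(=O)c(-c4ccc(OC)cc4)coc23)c1 | intermediate
22 | cesium 2-[(E)-3-methoxy-2-Ar-acryloyl]-3,5-dimethoxyphenoxide | [Cs+].CO/C=C(/C(=O)c1c([O-])cc(OC)cc1OC)c1ccc(OC)c(-c2c(OC)cc(OC)c3c(=O)c(-c4ccc(OC)cc4)coc23)c1 | intermediate
23 | racemic hexa-O-methylbisoflavolin D, 8-[5-(5,7-dimethoxy-4-oxo-4H-chromen-3-yl)-2-methoxyphenyl]-5,7-dimethoxy-3-(4-methoxyphenyl)-4H-chromen-4-one | O=c1c(-c2ccc(OC)c(-c3c(OC)cc(OC)c4c(=O)c(-c5ccc(OC)cc5)coc34)c2)coc2cc(OC)cc(OC)c12 | intermediate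
24 | (M)-hexa-O-methylbisoflavolin D, (M) axis between C3' of unit 1 and C8 of unit 2 | O=c1c(-c2ccc(OC)c(-c3c(OC)cc(OC)c4c(=O)c(-c5ccc(OC)cc5)coc34)c2)coc2cc(OC)cc(OC)c12 | intermediate
25 | (M)-bisoflavolin D, (M)-8-[5-(5,7-dihydroxy-4-oxo-4H-chromen-3-yl)-2-hydroxyphenyl]-5,7-dihydroxy-3-(4-hydroxyphenyl)-4H-chromen-4-one | O=c1c(-c2ccc(O)c(-c3c(O)cc(O)c4c(=O)c(-c5ccc(O)cc5)coc34)c2)coc2cc(O)cc(O)c12 | target

**Summary**

Total step count: 13.
Longest linear sequence: 8 steps (steps 3, 4, 5, 6, 7, 11, 12 and 13, from acid 4).

**Steps most likely to fail**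

Step 11. The carbanion may be protonated before the acyl shift, which stops the sequence at the O-aryl ester, or it may attack the methoxy-bearing alkene carbon instead of the weakly electrophilic vinylogous carbonate carbonyl. In that case ring C of unit 1 would be built by the classical deoxybenzoin route, which sets out from ester 5. Miyaura borylation of 5 (B2pin2, PdCl2(dppf), KOAc, dioxane, 90 °C) would give tert-butyl 2-[4-methoxy-3-(4,4,5,5-tetramethyl-1,3,2-dioxaborolan-2-yl)phenyl]acetate F1. Suzuki–Miyaura coupling of F1 with iodide 3 (Pd(OAc)2, SPhos, K3PO4, toluene/H2O, 80 °C) would give tert-butyl 2-{3-[5,7-dimethoxy-3-(4-methoxyphenyl)-4-oxo-4H-chromen-8-yl]-4-methoxyphenyl}acetate F2. Acidolysis (CF3CO2H, CH2Cl2) would free 2-{3-[5,7-dimethoxy-3-(4-methoxyphenyl)-4-oxo-4H-chromen-8-yl]-4-methoxyphenyl}acetic acid F3. Friedel–Crafts acylation of 3,5-dimethoxyphenol 11 with F3 in BF3·OEt2 at 80 °C, ortho to the free hydroxyl, would give 1-(2-hydroxy-4,6-dimethoxyphenyl)-2-Ar-ethanone F4. Heating F4 with N,N-dimethylformamide dimethyl acetal in toluene (enaminone formation, then cyclisation with loss of dimethylamine) would close ring C and come back to the route at racemic hexamethyl ether 23.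

Step 6. Transmetalation at the doubly ortho-substituted C8 may be slow, so that protodeboronation of the boronate, loss of iodine from the iodide and opening of the pyranone by the aqueous base compete. The C3'–C8 bond would then be made by a base-free Stille coupling that sets out from bromide 7. Stannylation with Me3SnSnMe3 (Pd(PPh3)4, toluene, 100 °C) would give tert-butyl (E)-3-methoxy-2-[4-methoxy-3-(trimethylstannyl)phenyl]acrylate F5. F5 would be coupled with iodide 3 under copper-assisted conditions (Pd(PPh3)4, CuI, CsF, DMF, 45 °C) and the route is rejoined at biaryl ester 9.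

Step 13. The two C7 methyl ethers may cleave too slowly at low temperature, and the warming needed to finish them may allow rotation about the axis. The last two operations would then be inverted, setting out from racemic 23. Exhaustive demethylation without the temperature limit (BBr3, CH2Cl2, up to 40 °C) would give racemic bisoflavolin D F6. Its atropisomers would be separated on an immobilised cellulose tris(3,5-dichlorophenylcarbamate) phase under reversed-phase conditions (MeCN/H2O/HCO2H, 20 °C), which arrives directly at target 25.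

**Further compounds**

F1 | step 11 | tert-butyl 2-[4-methoxy-3-(4,4,5,5-tetramethyl-1,3,2-dioxaborolan-2-yl)phenyl]acetate | COc1ccc(CC(=O)OC(C)(C)C)cc1B1OC(C)(C)C(C)(C)O1
F2 | step 11 | tert-butyl 2-{3-[5,7-dimethoxy-3-(4-methoxyphenyl)-4-oxo-4H-chromen-8-yl]-4-methoxyphenyl}acetate (racemic axis) | COc1ccc(CC(=O)OC(C)(C)C)cc1-c1c(OC)cc(OC)c2c(=O)c(-c3ccc(OC)cc3)coc12
F3 | step 11 | 2-{3-[5,7-dimethoxy-3-(4-methoxyphenyl)-4-oxo-4H-chromen-8-yl]-4-methoxyphenyl}acetic acid (racemic axis) | COc1ccc(CC(=O)O)cc1-c1c(OC)cc(OC)c2c(=O)c(-c3ccc(OC)cc3)coc12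
F4 | step 11 | 1-(2-hydroxy-4,6-dimethoxyphenyl)-2-{3-[5,7-dimethoxy-3-(4-methoxyphenyl)-4-oxo-4H-chromen-8-yl]-4-methoxyphenyl}ethanone (racemic axis) | COc1ccc(CC(=O)c2c(O)cc(OC)cc2OC)cc1-c1c(OC)cc(OC)c2c(=O)c(-c3ccc(OC)cc3)coc12
F5 | step 6 | tert-butyl (E)-3-methoxy-2-[4-methoxy-3-(trimethylstannyl)phenyl]acrylate | CO/C=C(/C(=O)OC(C)(C)C)c1ccc(OC)c([Sn](C)(C)C)c1
F6 | step 13 | racemic bisoflavolin D | O=c1c(-c2ccc(O)c(-c3c(O)cc(O)c4c(=O)c(-c5ccc(O)cc5)coc34)c2)coc2cc(O)cc(O)c12
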